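**Retrosynthetic overview**

- Gancaonin H is an isoflavone: ring B sits on C3, not C2, of pyranone ring C, and the pyran ether oxygen on C4' is para to C1'. An aryl group of this kind migrates readily in a cationic 1,2-shift, so the C3–C1' and O1–C2 bonds are both made from a 2'-hydroxychalcone by oxidative β→α aryl migration and acid ring closure.
- The chalcone comes from a Claisen–Schmidt condensation of 2,4-bis(benzyloxy)-6-hydroxyacetophenone (ring A) with 8-(benzyloxy)-2,2-dimethylchroman-6-carbaldehyde (ring B, with its pyran ring kept saturated because the oxidant attacks alkenes).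
- After the shift: debenzylation, 7,3'-bis-MOM protection, DDQ dehydrogenation of the chroman to the chromene, then the C6 prenyl group by 5-O-allylation, Claisen shift to C6 and cross-metathesis, and MOM removal.
- Ring order: the benzene rings A and B are bought; the pyran ring on ring B is closed first (propargyl ether Claisen), pyranone ring C is closed in the key step, and the pyran alkene is restored afterwards.

Key step: step 7

Assumption: with one equivalent of carbonate, 3,4-dihydroxybenzaldehyde is ionised and alkylated at the 4-OH, which is para to the formyl group and the more acidic. The target has no stereocentre; the single stereocentre that appears on the way (in the acetal of the key step) is racemic and is erased.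

**Route**

Step 1
Reactants: 1 2,4,6-trihydroxyacetophenone; 2 benzyl bromide
Product: 3 1-[2,4-bis(benzyloxy)-6-hydroxyphenyl]ethan-1-one
Conditions: BnBr (2.1 equiv), K2CO3 (2.2 equiv), DMF, 0 °C → rt
Reagents that add atoms: benzyl bromide, BrCc1ccccc1
Why: Williamson etherification; after the para and one ortho hydroxyl are benzylated, the remaining ortho OH is locked in a hydrogen bond to the acetyl carbonyl and is the least nucleophilic, so alkylation with two equivalents should stop at the dibenzyl ether.

Step 2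
Reactants: 4 3,4-dihydroxybenzaldehyde; 5 3-chloro-3-methylbut-1-yne
Product: 6 3-hydroxy-4-[(2-methylbut-3-yn-2-yl)oxy]benzaldehyde
Conditions: 5 (1.5 equiv), K2CO3 (1.1 equiv), KI (0.2 equiv), CuI (2 mol %), DMF, 50 °C, argon
Reagents that add atoms: 3-chloro-3-methylbut-1-yne, CC(C)(Cl)C#C
Why: Williamson-type O-alkylation with a tertiary propargylic chloride under CuI/KI assistance; the 4-OH is para to the formyl group and the more acidic, so with one equivalent of base its phenoxide should react and the 3-OH stay free.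

Step 3
Reactants: 6 3-hydroxy-4-[(2-methylbut-3-yn-2-yl)oxy]benzaldehyde
Product: 7 8-hydroxy-2,2-dimethyl-2H-chromene-6-carbaldehyde
Conditions: PhNEt2, 190 °C
Reagents that add atoms: none
Why: thermal aryl propargyl ether Claisen rearrangement to C5, the only ortho position that bears hydrogen, followed by tautomerisation, 1,5-hydrogen shift and 6π oxa-electrocyclisation, the standard entry to 2,2-dimethyl-2H-chromenes.

Step 4
Reactants: 7 8-hydroxy-2,2-dimethyl-2H-chromene-6-carbaldehyde
Product: 8 8-hydroxy-2,2-dimethylchroman-6-carbaldehyde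
Conditions: H2 (1 atm), 10% Pd/C, Ph2S (cat.), EtOAc, rt
Reagents that add atoms: none
Why: catalytic hydrogenation of the cis-disubstituted styrene-type alkene; Pd/C moderated with diphenyl sulfide in an aprotic solvent should saturate C3=C4 and spare the aryl aldehyde, and it removes the alkene that the oxidant of step 7 would attack.

Step 5
Reactants: 8 8-hydroxy-2,2-dimethylchroman-6-carbaldehyde; 2 benzyl bromide
Product: 9 8-(benzyloxy)-2,2-dimethylchroman-6-carbaldehyde
Conditions: BnBr (1.2 equiv), K2CO3 (1.5 equiv), DMF, rt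
Reagents that add atoms: benzyl bromide, BrCc1ccccc1
Why: Williamson benzylation of the only phenol; the aldehyde and the chroman ether are inert to these conditions.

Step 6
Reactants: 3 1-[2,4-bis(benzyloxy)-6-hydroxyphenyl]ethan-1-one; 9 8-(benzyloxy)-2,2-dimethylchroman-6-carbaldehyde
Product: 10 (E)-1-[2,4-bis(benzyloxy)-6-hydroxyphenyl]-3-[8-(benzyloxy)-2,2-dimethylchroman-6-yl]prop-2-en-1-one
Conditions: KOH (50% aq.), EtOH–THF, rt, 36 h; then dilute HCl to pH 5
Reagents that add atoms: none
Why: Claisen–Schmidt (crossed aldol) condensation of the methyl ketone enolate with the non-enolisable aldehyde; E1cB dehydration should give the thermodynamically favoured E-enone.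

Step 7
Reactants: 10 (E)-1-[2,4-bis(benzyloxy)-6-hydroxyphenyl]-3-[8-(benzyloxy)-2,2-dimethylchroman-6-yl]prop-2-en-1-one
Product: 12 5,7-bis(benzyloxy)-3-[8-(benzyloxy)-2,2-dimethylchroman-6-yl]-4H-chromen-4-one, via racemic dimethyl acetal 11 (not isolated)
Conditions: Tl(NO3)3·3H2O (1.2 equiv), MeOH–CH(OMe)3–CH2Cl2, rt; filter; then 10% aq. HCl, MeOH–THF, 60 °C
Reagents that add atoms: none
Why: Electrophilic trivalent thallium adds to the enone C=C of 10 with methanol at the benzylic β-carbon (oxythallation); the weak C–Tl bond at the α-carbon then ionises with reduction to monovalent thallium while ring B bridges as a phenonium ion and moves from Cβ to Cα, leaving at Cβ a methoxycarbenium ion that methanol traps as dimethyl acetal 11. The closest known reaction type is the Tl(NO3)3 oxidative rearrangement of 2'-hydroxychalcones to 1,2-diaryl-3,3-dimethoxypropan-1-ones and their acid cyclisation to isoflavones. With HCl the acetal of 11 ionises to an oxocarbenium ion that the ortho phenol oxygen attacks in a 6-exo-trig closure (bond O1–C2), and loss of the second methanol gives the C2=C3 bond of pyranone ring C. No stereocentre is formed in 12, since the α-stereocentre of racemic 11 becomes sp2 C3. The step needs aryl migration to win over aroyl or hydride shift and over attack of the phenol at Cα (aurone path); the chroman ether oxygen, para to the migrating carbon, stabilises the phenonium bridge and makes ring B the best migrating group. Chemoselectivity should hold because 10 has no other alkene (the pyran ring is saturated, the prenyl group is not yet present) and every phenol except the one needed for ring closure is benzylated.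

Step 8
Reactants: 12 5,7-bis(benzyloxy)-3-[8-(benzyloxy)-2,2-dimethylchroman-6-yl]-4H-chromen-4-one
Product: 13 5,7-dihydroxy-3-(8-hydroxy-2,2-dimethylchroman-6-yl)-4H-chromen-4-one
Conditions: H2 (1 atm), 10% Pd/C, EtOAc–MeOH, rt, stopped after uptake of 3 equiv
Reagents that add atoms: none
Why: hydrogenolysis of three aryl benzyl ethers over Pd/C; at 1 atm and room temperature the C2=C3 bond of the chromone, a vinylogous ester, should survive if the reaction is stopped at three equivalents.

Step 9
Reactants: 13 5,7-dihydroxy-3-(8-hydroxy-2,2-dimethylchroman-6-yl)-4H-chromen-4-one; 14 chloromethyl methyl ether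
Product: 15 5-hydroxy-7-(methoxymethoxy)-3-[8-(methoxymethoxy)-2,2-dimethylchroman-6-yl]-4H-chromen-4-one
Conditions: MOMCl (2.2 equiv), iPr2NEt (3 equiv), CH2Cl2, 0 °C → rt
Reagents that add atoms: chloromethyl methyl ether, COCCl
Why: O-alkylation with MOMCl and a hindered amine base; the 5-OH is hydrogen-bonded to the C4 carbonyl and should stay free, so only the 7-OH and the ring B hydroxyl are masked.

Step 10
Reactants: 15 5-hydroxy-7-(methoxymethoxy)-3-[8-(methoxymethoxy)-2,2-dimethylchroman-6-yl]-4H-chromen-4-one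
Product: 16 5-hydroxy-7-(methoxymethoxy)-3-[8-(methoxymethoxy)-2,2-dimethyl-2H-chromen-6-yl]-4H-chromen-4-one
Conditions: DDQ (1.5 equiv), dry 1,4-dioxane, reflux
Reagents that add atoms: none
Why: DDQ dehydrogenation of a 2,2-dimethylchroman to the 2H-chromene; hydride abstraction from benzylic C4 is assisted by the ring oxygen ortho to C4a and loss of a C3 proton gives the alkene, and it is done now because a later prenyl group next to a phenol would itself be oxidised by DDQ.

Step 11
Reactants: 16 5-hydroxy-7-(methoxymethoxy)-3-[8-(methoxymethoxy)-2,2-dimethyl-2H-chromen-6-yl]-4H-chromen-4-one; 17 allyl bromide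
Product: 18 5-(allyloxy)-7-(methoxymethoxy)-3-[8-(methoxymethoxy)-2,2-dimethyl-2H-chromen-6-yl]-4H-chromen-4-one
Conditions: allyl bromide (3 equiv), K2CO3 (4 equiv), DMF, 60 °C
Reagents that add atoms: allyl bromide, C=CCBr
Why: Williamson allylation of the chelated 5-OH, which needs excess carbonate in warm DMF; the MOM ethers and the chromene are stable to base.

Step 12
Reactants: 18 5-(allyloxy)-7-(methoxymethoxy)-3-[8-(methoxymethoxy)-2,2-dimethyl-2H-chromen-6-yl]-4H-chromen-4-one
Product: 19 6-allyl-5-hydroxy-7-(methoxymethoxy)-3-[8-(methoxymethoxy)-2,2-dimethyl-2H-chromen-6-yl]-4H-chromen-4-one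
Conditions: PhNEt2, 200 °C, sealed tube
Reagents that add atoms: none
Why: aromatic Claisen rearrangement; the [3,3] shift from O5 should end at C6, the one ortho carbon that carries hydrogen (the other ortho carbon is ring-fusion C4a), and tautomerisation restores the chelated 5-OH.

Step 13
Reactants: 19 6-allyl-5-hydroxy-7-(methoxymethoxy)-3-[8-(methoxymethoxy)-2,2-dimethyl-2H-chromen-6-yl]-4H-chromen-4-one; 20 2-methylbut-2-ene
Product: 21 5-hydroxy-7-(methoxymethoxy)-3-[8-(methoxymethoxy)-2,2-dimethyl-2H-chromen-6-yl]-6-(3-methylbut-2-en-1-yl)-4H-chromen-4-one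
Conditions: RuCl2(=CHPh)(PCy3)(H2IMes) (second-generation Grubbs catalyst, 5 mol %), 2-methylbut-2-ene–CH2Cl2, 40 °C, sealed tube
Reagents that add atoms: 2-methylbut-2-ene, CC=C(C)C
Why: olefin cross-metathesis of the terminal allyl alkene with excess 2-methylbut-2-ene, a standard way to turn an aryl allyl group into a prenyl group; the chromene alkene is internal, conjugated and flanked by a quaternary carbon in an unstrained ring, so it should not take part.

Step 14
Reactants: 21 5-hydroxy-7-(methoxymethoxy)-3-[8-(methoxymethoxy)-2,2-dimethyl-2H-chromen-6-yl]-6-(3-methylbut-2-en-1-yl)-4H-chromen-4-one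
Product: 22 Gancaonin H
Conditions: 3 M HCl in MeOH, THF co-solvent, rt → 40 °C
Reagents that add atoms: none
Why: acid-catalysed acetal exchange with methanol removes both MOM ethers; dilute methanolic HCl at low temperature is chosen so that the prenyl alkene is not protonated and cyclised onto the neighbouring phenols.

**Compound list**

1 | 2,4,6-trihydroxyacetophenone | CC(=O)c1c(O)cc(O)cc1O | starting material
2 | benzyl bromide | BrCc1ccccc1 | starting material
3 | 1-[2,4-bis(benzyloxy)-6-hydroxyphenyl]ethan-1-one | CC(=O)c1c(O)cc(OCc2ccccc2)cc1OCc1ccccc1 | intermediate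
4 | 3,4-dihydroxybenzaldehyde | O=Cc1ccc(O)c(O)c1 | starting material
5 | 3-chloro-3-methylbut-1-yne | CC(C)(Cl)C#C | starting material
6 | 3-hydroxy-4-[(2-methylbut-3-yn-2-yl)oxy]benzaldehyde | C#CC(C)(C)Oc1ccc(C=O)cc1O | intermediate
7 | 8-hydroxy-2,2-dimethyl-2H-chromene-6-carbaldehyde | CC1(C)C=Cc2cc(C=O)cc(O)c2O1 | intermediate
8 | 8-hydroxy-2,2-dimethylchroman-6-carbaldehyde | CC1(C)CCc2cc(C=O)cc(O)c2O1 | intermediate
9 | 8-(benzyloxy)-2,2-dimethylchroman-6-carbaldehyde | CC1(C)CCc2cc(C=O)cc(OCc3ccccc3)c2O1 | intermediate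
10 | (E)-1-[2,4-bis(benzyloxy)-6-hydroxyphenyl]-3-[8-(benzyloxy)-2,2-dimethylchroman-6-yl]prop-2-en-1-one | O=C(/C=C/c1cc(OCc2ccccc2)c2OC(C)(C)CCc2c1)c1c(O)cc(OCc2ccccc2)cc1OCc1ccccc1 | intermediate
11 | 1-[2,4-bis(benzyloxy)-6-hydroxyphenyl]-2-[8-(benzyloxy)-2,2-dimethylchroman-6-yl]-3,3-dimethoxypropan-1-one (racemic) | COC(OC)C(c1cc(OCc2ccccc2)c2OC(C)(C)CCc2c1)C(=O)c1c(O)cc(OCc2ccccc2)cc1OCc1ccccc1 | intermediate (not isolated)
12 | 5,7-bis(benzyloxy)-3-[8-(benzyloxy)-2,2-dimethylchroman-6-yl]-4H-chromen-4-one | O=c1c(-c2cc(OCc3ccccc3)c3OC(C)(C)CCc3c2)coc2cc(OCc3ccccc3)cc(OCc3ccccc3)c12 | intermediate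
13 | 5,7-dihydroxy-3-(8-hydroxy-2,2-dimethylchroman-6-yl)-4H-chromen-4-one | O=c1c(-c2cc(O)c3OC(C)(C)CCc3c2)coc2cc(O)cc(O)c12 | intermediate
14 | chloromethyl methyl ether | COCCl | starting material
15 | 5-hydroxy-7-(methoxymethoxy)-3-[8-(methoxymethoxy)-2,2-dimethylchroman-6-yl]-4H-chromen-4-one | COCOc1cc(O)c2c(c1)occ(-c1cc(OCOC)c3OC(C)(C)CCc3c1)c2=O | intermediate
16 | 5-hydroxy-7-(methoxymethoxy)-3-[8-(methoxymethoxy)-2,2-dimethyl-2H-chromen-6-yl]-4H-chromen-4-one | COCOc1cc(O)c2c(c1)occ(-c1cc(OCOC)c3OC(C)(C)C=Cc3c1)c2=O | intermediate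
17 | allyl bromide | C=CCBr | starting material
18 | 5-(allyloxy)-7-(methoxymethoxy)-3-[8-(methoxymethoxy)-2,2-dimethyl-2H-chromen-6-yl]-4H-chromen-4-one | C=CCOc1cc(OCOC)cc2occ(-c3cc(OCOC)c4OC(C)(C)C=Cc4c3)c(=O)c12 | intermediate
19 | 6-allyl-5-hydroxy-7-(methoxymethoxy)-3-[8-(methoxymethoxy)-2,2-dimethyl-2H-chromen-6-yl]-4H-chromen-4-one | C=CCc1c(OCOC)cc2occ(-c3cc(OCOC)c4OC(C)(C)C=Cc4c3)c(=O)c2c1O | intermediate
20 | 2-methylbut-2-ene | CC=C(C)C | starting material
21 | 5-hydroxy-7-(methoxymethoxy)-3-[8-(methoxymethoxy)-2,2-dimethyl-2H-chromen-6-yl]-6-(3-methylbut-2-en-1-yl)-4H-chromen-4-one | CC(C)=CCc1c(OCOC)cc2occ(-c3cc(OCOC)c4OC(C)(C)C=Cc4c3)c(=O)c2c1O | intermediate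
22 | Gancaonin H, 5,7-dihydroxy-3-(8-hydroxy-2,2-dimethyl-2H-chromen-6-yl)-6-(3-methylbut-2-en-1-yl)-4H-chromen-4-one | CC(C)=CCc1c(O)cc2occ(-c3cc(O)c4c(c3)C=CC(C)(C)O4)c(=O)c2c1O | target

**Step count**

Total step count: 14.
Longest linear sequence: 13 steps (steps 2–14, from 3,4-dihydroxybenzaldehyde 4).

**Steps most likely to fail**

Step 7. The electron-rich ring A with its free phenol may be oxidised by trivalent thallium, or the phenol may attack the α-carbon before the aryl group has moved (aurone path), so that little acetal forms. Fallback: set out from chalcone 10 and close the ring first by oxa-Michael addition (NaOAc, EtOH, reflux) to give racemic flavanone 5,7-bis(benzyloxy)-2-[8-(benzyloxy)-2,2-dimethylchroman-6-yl]chroman-4-one F1, in which the phenol oxygen is already O1. Then apply the known oxidative 2,3-aryl migration of flavanones with PhI(OH)OTs (trivalent iodine) in MeCN at reflux: the enol of F1 is iodinated at C3, ring B shifts from C2 to C3 as iodobenzene leaves, and the C2 oxocarbenium ion loses a proton. This should give isoflavone 12, where the route is rejoined.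

Step 10. Hydride abstraction from C4 of the chroman may be slow, and on long heating DDQ may oxidise the chelated phenol ring or its acidic hydroquinone may cleave the MOM ethers. Fallback: set out from triol 13 and acetylate all three phenols (Ac2O, pyridine) to 3-(8-acetoxy-2,2-dimethylchroman-6-yl)-4-oxo-4H-chromene-5,7-diyl diacetate F2, whose rings are deactivated towards electrophilic bromine. Radical bromination at benzylic C4 of the chroman (NBS, AIBN cat., PhCF3, reflux) should give racemic 3-(8-acetoxy-4-bromo-2,2-dimethylchroman-6-yl)-4-oxo-4H-chromene-5,7-diyl diacetate F3, which is not isolated but treated with Et3N to eliminate HBr and give 3-(8-acetoxy-2,2-dimethyl-2H-chromen-6-yl)-4-oxo-4H-chromene-5,7-diyl diacetate F4. Methanolysis (K2CO3, MeOH, rt) frees 5,7-dihydroxy-3-(8-hydroxy-2,2-dimethyl-2H-chromen-6-yl)-4H-chromen-4-one F5, and MOMCl/iPr2NEt as in step 9 should give 16, where the route is rejoined.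

Step 14. Under acid the prenyl alkene may be protonated and captured by the 5-OH or 7-OH (closure to a dimethylchroman), or may add HCl or methanol, before both MOM ethers are gone. Fallback: change the order. Set out from allyl compound 19 and remove the two MOM ethers there (3 M HCl in MeOH, 40 °C; the monosubstituted allyl alkene is much less easily protonated) to give 6-allyl-5,7-dihydroxy-3-(8-hydroxy-2,2-dimethyl-2H-chromen-6-yl)-4H-chromen-4-one F6. The cross-metathesis with 2-methylbut-2-ene (conditions of step 13, which tolerate free phenols) is then run as the last step and should give 22 directly.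

**Further compounds**

F1 | step 7 | 5,7-bis(benzyloxy)-2-[8-(benzyloxy)-2,2-dimethylchroman-6-yl]chroman-4-one (racemic) | O=C1CC(c2cc(OCc3ccccc3)c3OC(C)(C)CCc3c2)Oc2cc(OCc3ccccc3)cc(OCc3ccccc3)c21
F2 | step 10 | 3-(8-acetoxy-2,2-dimethylchroman-6-yl)-4-oxo-4H-chromene-5,7-diyl diacetate | CC(=O)Oc1cc(OC(C)=O)c2c(c1)occ(-c1cc(OC(C)=O)c3OC(C)(C)CCc3c1)c2=O
F3 | step 10 | 3-(8-acetoxy-4-bromo-2,2-dimethylchroman-6-yl)-4-oxo-4H-chromene-5,7-diyl diacetate (racemic) | CC(=O)Oc1cc(OC(C)=O)c2c(c1)occ(-c1cc(OC(C)=O)c3OC(C)(C)CC(Br)c3c1)c2=O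
F4 | step 10 | 3-(8-acetoxy-2,2-dimethyl-2H-chromen-6-yl)-4-oxo-4H-chromene-5,7-diyl diacetate | CC(=O)Oc1cc(OC(C)=O)c2c(c1)occ(-c1cc(OC(C)=O)c3OC(C)(C)C=Cc3c1)c2=O
F5 | step 10 | 5,7-dihydroxy-3-(8-hydroxy-2,2-dimethyl-2H-chromen-6-yl)-4H-chromen-4-one | O=c1c(-c2cc(O)c3OC(C)(C)C=Cc3c2)coc2cc(O)cc(O)c12
F6 | step 14 | 6-allyl-5,7-dihydroxy-3-(8-hydroxy-2,2-dimethyl-2H-chromen-6-yl)-4H-chromen-4-one | C=CCc1c(O)cc2occ(-c3cc(O)c4OC(C)(C)C=Cc4c3)c(=O)c2c1O
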